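**Plan**

Numbering: ring O1–O2–C3–C4–C5–C6; C3 carries CH2CO2H, C4 a methyl, C6 a methyl and the chain C7H2–C8H(CH3)–(C9 to C16)H2–phenyl.
Cuts, backwards: the ester C–O bond; C3–CH2CO2Me and then C6–CH3, each made on a peroxycarbenium ion of one 3,6-dimethoxy-1,2-dioxane; O2–C3 (peroxyacetal exchange), with O1–O2 taken from ozone on a C6=CH2 alkene; C9–C10 (Grignard–tosylate coupling); C4–C5 and C7–C8 (double enolate alkylation).
Enabling feature: the quaternary peroxide carbon C6 (bonded to O1, CH3, C5 and C7) lies between two like arms, C5–C4(CH3) in the ring and C7–C8(CH3) in the chain, of the same spatial sense. While C6 is sp2 (first C=CH2, then C=O1+) the C3–C9 segment is C2-symmetric, so one auxiliary can set both methyl-bearing centres, and the flat C6 cation has only the ring C4 methyl nearby to tell its faces apart.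
Forward: the C3–C9 chain grows in both directions from a central three-carbon unit, is extended at either end to the phenyl terminus, the single ring is closed as a 3,6-bis(peroxyacetal), and the exocyclic C–C bonds follow at C6 and then at C3.
Stereochemistry: C4 and C8 from alkylation of the (R)-4-benzyloxazolidinone imide; C6 from axial methyl transfer trans to the equatorial C4 methyl; C3 from axial attack on the conformationally locked C3 cation, cis to the C4 methyl.

Key step: step 9

Assumption: every acetal-type centre that later passes through a planar cation (C4 of the methoxy hydroperoxide, C3 and C6 of the bis(peroxyacetal), C3 of its methylation product) is carried as an epimer mixture without separation.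

**Route**

Step 1
Reactants: 1 3-chloro-2-(chloromethyl)prop-1-ene
Product: 2 3-iodo-2-(iodomethyl)prop-1-ene
Conditions: NaI (2.5 equiv), acetone, rt, dark
Reagents that add atoms: sodium iodide, [Na+].[I-]
Why: Finkelstein exchange, in which iodide displaces both allylic chlorides by SN2 and the precipitation of NaCl from acetone drives the equilibrium; the diiodide is wanted because imide enolates alkylate cleanly at low temperature only with the most reactive allylic halides.

Step 2
Reactants: 3 (4R)-4-benzyl-3-propanoyl-1,3-oxazolidin-2-one; 2 3-iodo-2-(iodomethyl)prop-1-ene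
Product: 6 (4R,4'R)-3,3'-[(2S,6S)-2,6-dimethyl-4-methylideneheptanedioyl]bis(4-benzyl-1,3-oxazolidin-2-one), via sodium Z-enolate 4 (not isolated), via monoalkylated allylic iodide 5 (not isolated)
Conditions: 3 (2.4 equiv), NaN(SiMe3)2 (2.4 equiv), THF, −78 °C; then 2 (1.0 equiv), −78 to −40 °C
Reagents that add atoms: none
Why: Twofold Evans asymmetric alkylation, in which the chelated Z-enolate 4 is shielded on one face by the benzyl group, so each allylic iodide terminus is attacked from the open face and both new centres (the later C4 and C8) should come out 2S; a mismatched second alkylation would give a separable diastereomer, so the C2-symmetric 6 should be of high enantiomeric purity.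

Step 3
Reactants: 6 (4R,4'R)-3,3'-[(2S,6S)-2,6-dimethyl-4-methylideneheptanedioyl]bis(4-benzyl-1,3-oxazolidin-2-one)
Product: 7 (2S,6S)-2,6-dimethyl-4-methylideneheptane-1,7-diol
Conditions: LiBH4, MeOH, THF, 0 °C; aqueous work-up
Reagents that add atoms: none
Why: Reductive cleavage of an N-acyloxazolidinone with LiBH4, in which hydride adds to the exocyclic carbonyl and the released aldehyde is reduced further without enolisation of the α-methyl centres; the auxiliary is recovered and the isolated alkene is untouched.

Step 4
Reactants: 7 (2S,6S)-2,6-dimethyl-4-methylideneheptane-1,7-diol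
Product: 8 (2S,6S)-7-hydroxy-2,6-dimethyl-4-methylideneheptyl 4-methylbenzenesulfonate
Conditions: TsCl (1.05 equiv), Ag2O (1.5 equiv), KI (0.2 equiv), CH2Cl2, 0 °C to rt
Reagents that add atoms: 4-toluenesulfonyl chloride, Cc1ccc(cc1)S(=O)(=O)Cl
Why: Ag2O-mediated monosulfonylation of a symmetric diol; the two hydroxyl groups are interchanged by the C2 axis, so either one gives the same compound, and the silver oxide protocol should favour the mono- over the bis-tosylate.

Step 5
Reactants: 8 (2S,6S)-7-hydroxy-2,6-dimethyl-4-methylideneheptyl 4-methylbenzenesulfonate; 9 (7-bromoheptyl)benzene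
Product: 11 (2S,6R)-2,6-dimethyl-4-methylidene-14-phenyltetradecan-1-ol, via (7-phenylheptyl)magnesium bromide 10 (not isolated)
Conditions: 9, Mg, THF, rt to 40 °C; then 8, Li2CuCl4 (5 mol%), 10 (3 equiv), THF, −78 to 0 °C; cold 1 M HCl
Reagents that add atoms: none
Why: Copper-catalysed sp3–sp3 cross-coupling of a primary alkyl Grignard reagent with a primary tosylate; one equivalent of 10 is spent on the free hydroxyl group, the alkoxide is inert, and displacement at CH2–OTs leaves the neighbouring methyl-bearing centre (now C8, its descriptor changing to R only by priority) untouched.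

Step 6
Reactants: 11 (2S,6R)-2,6-dimethyl-4-methylidene-14-phenyltetradecan-1-ol
Product: 12 (2S,6R)-2,6-dimethyl-4-methylidene-14-phenyltetradecanal
Conditions: TEMPO (2,2,6,6-tetramethylpiperidin-1-oxyl, 10 mol%), PhI(OAc)2 (1.1 equiv), CH2Cl2, rt
Reagents that add atoms: none
Why: Oxoammonium-mediated oxidation of a primary alcohol, which stops at the aldehyde under nearly neutral conditions, so the α-methyl centre (later C4) should not epimerise and the 1,1-disubstituted alkene is not attacked.

Step 7
Reactants: 12 (2S,6R)-2,6-dimethyl-4-methylidene-14-phenyltetradecanal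
Product: 13 (2S,6R)-1,1-dimethoxy-2,6-dimethyl-4-methylidene-14-phenyltetradecane
Conditions: HC(OMe)3 (3 equiv), MeOH, pyridinium 4-toluenesulfonate (5 mol%), rt
Reagents that add atoms: trimethyl orthoformate, COC(OC)OC; methanol, CO
Why: Acid-catalysed acetalisation with the orthoformate as water scavenger; the weak acid at room temperature should neither enolise the aldehyde nor add methanol to the alkene, and the acetal supplies the leaving group for the ring closure.

Step 8
Reactants: 13 (2S,6R)-1,1-dimethoxy-2,6-dimethyl-4-methylidene-14-phenyltetradecane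
Product: 16 (4S)-3,6-dimethoxy-4-methyl-6-[(2R)-2-methyl-10-phenyldecyl]-1,2-dioxane (C3/C6 epimer mixture), via carbonyl oxide 14 (not isolated), via methoxy hydroperoxide 15 (not isolated)
Conditions: O3 (to consumption of the alkene, no excess), CH2Cl2/MeOH 4:1, −78 °C, N2 purge; solvent exchange to CH2Cl2; camphorsulfonic acid (0.1 equiv), 4 Å molecular sieves, 0 °C to rt
Reagents that add atoms: ozone, [O-][O+]=O; methanol, CO
Why: Ozonolysis by the Criegee mechanism followed by acid-catalysed peroxyacetal exchange: the primary ozonide should fragment mainly to formaldehyde and the more substituted carbonyl oxide 14, methanol traps this as the α-methoxy hydroperoxide 15, and under acid its OOH oxygen closes the six-membered ring on the C3 oxocarbenium ion (6-exo-trig, O2–C3 bond), so both peroxide oxygens come from ozone.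

Step 9
Reactants: 16 (4S)-3,6-dimethoxy-4-methyl-6-[(2R)-2-methyl-10-phenyldecyl]-1,2-dioxane (C3/C6 epimer mixture); 17 trimethylaluminium
Product: 19 (4S,6R)-3-methoxy-4,6-dimethyl-6-[(2R)-2-methyl-10-phenyldecyl]-1,2-dioxane (C3 epimer mixture), via C6 peroxycarbenium ion 18 (not isolated)
Conditions: AlMe3 (3 equiv, toluene solution), Me3SiOTf (0.1 equiv), CH2Cl2, −78 to −40 °C; then aq. KNaC4H4O6 (potassium sodium tartrate)
Reagents that add atoms: none
Why: Proposed new method: AlMe3, made more Lewis acidic by a small charge of Me3SiOTf (which ends up as Me2AlOTf), should bind the methoxy oxygen of the tertiary C6 peroxyketal, the most basic oxygen there, and ionise it to the peroxycarbenium ion 18 (C6=O1+), to which a methyl group is then passed from aluminium. The closest known reactions are Lewis-acid-mediated allylations and Mukaiyama-type additions to cyclic peroxyketals through peroxycarbenium ions and the AlMe3 C-methylation of anomeric acetals and ketals, which is also known for lactol derivatives that hold a peroxide elsewhere in the ring system. No ring is closed in this step: the 1,2-dioxane is in place since step 8 and only the exocyclic C6–CH3 bond forms. The one new stereocentre, quaternary C6, is controlled by the C4 methyl group: it sits pseudo-equatorial in the half-chair of 18 and methyl enters along the axial line that leads directly to a chair, which places the new methyl axial and trans to the C4 methyl and the C7 arm equatorial and cis to it, while the C3 and C6 epimers of 16 converge because C6 is planar in 18 and C3 is reset in step 10. The step needs site selectivity (C6 before C3) and face selectivity at C6; the first should follow from the much easier ionisation of a tertiary peroxyketal than of the secondary peroxyacetal at C3, the second from orbital overlap in the half-chair and not from the slight steric difference between a methyl group and a 2-methylalkyl chain, which a ring closure onto C6 would have to tell apart. The O–O bond, hindered on both sides by acetal carbons, should outlast the aluminium alkyl at low temperature.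

Step 10
Reactants: 19 (4S,6R)-3-methoxy-4,6-dimethyl-6-[(2R)-2-methyl-10-phenyldecyl]-1,2-dioxane (C3 epimer mixture); 20 tert-butyl[(1-methoxyethenyl)oxy]dimethylsilane
Product: 22 methyl 2-[(3S,4S,6R)-4,6-dimethyl-6-[(2R)-2-methyl-10-phenyldecyl]-1,2-dioxan-3-yl]acetate, via C3 peroxycarbenium ion 21 (not isolated)
Conditions: 20 (2.5 equiv), Me3SiOTf (0.3 equiv), CH2Cl2, −78 °C; then aq. NaHCO3
Reagents that add atoms: none
Why: Mukaiyama-type addition of a silyl ketene acetal to a cyclic peroxyacetal through its peroxycarbenium ion, catalytic in silyl triflate as in aldol-type acetal substitutions; 21 is locked in the half-chair with the C4 methyl and the C7 arm equatorial and the C6 methyl axial, and attack along the axial line at C3, on the face away from the axial C6 methyl, should put the acetate arm axial and cis to the C4 methyl (3S).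

Step 11
Reactants: 22 methyl 2-[(3S,4S,6R)-4,6-dimethyl-6-[(2R)-2-methyl-10-phenyldecyl]-1,2-dioxan-3-yl]acetate
Product: 23 2-[(3S,4S,6R)-4,6-dimethyl-6-[(2R)-2-methyl-10-phenyldecyl]-1,2-dioxan-3-yl]acetic acid
Conditions: LiOH·H2O (3 equiv), THF/H2O 3:1, 0 °C to rt; then 1 M HCl to pH 3 at 0 °C
Reagents that add atoms: lithium hydroxide, [Li+].[OH-]
Why: Saponification (acyl–oxygen cleavage by hydroxide) of the methyl ester, a usual last step for 1,2-dioxane-3-acetic acids; the dialkyl peroxide should survive cold dilute hydroxide and the short reaction time should avoid retro-oxa-Michael opening at C3.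

**Compound list**

1 | 3-chloro-2-(chloromethyl)prop-1-ene | C=C(CCl)CCl | starting material
2 | 3-iodo-2-(iodomethyl)prop-1-ene | C=C(CI)CI | intermediate
3 | (4R)-4-benzyl-3-propanoyl-1,3-oxazolidin-2-one | CCC(=O)N1[C@H](Cc2ccccc2)COC1=O | starting material
4 | sodium (Z)-1-[(4R)-4-benzyl-2-oxo-1,3-oxazolidin-3-yl]prop-1-en-1-olate (sodium Z-enolate of 3) | C/C=C(\[O-])N1[C@H](Cc2ccccc2)COC1=O.[Na+] | intermediate
5 | (4R)-4-benzyl-3-[(2S)-4-(iodomethyl)-2-methylpent-4-enoyl]-1,3-oxazolidin-2-one | O=C(N1[C@H](Cc2ccccc2)COC1=O)[C@@H](C)CC(=C)CI | intermediate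
6 | (4R,4'R)-3,3'-[(2S,6S)-2,6-dimethyl-4-methylideneheptanedioyl]bis(4-benzyl-1,3-oxazolidin-2-one) | O=C(N1[C@H](Cc2ccccc2)COC1=O)[C@@H](C)CC(=C)C[C@H](C)C(=O)N1[C@H](Cc2ccccc2)COC1=O | intermediate
7 | (2S,6S)-2,6-dimethyl-4-methylideneheptane-1,7-diol | OC[C@@H](C)CC(=C)C[C@H](C)CO | intermediate
8 | (2S,6S)-7-hydroxy-2,6-dimethyl-4-methylideneheptyl 4-methylbenzenesulfonate | Cc1ccc(cc1)S(=O)(=O)OC[C@@H](C)CC(=C)C[C@H](C)CO | intermediate
9 | (7-bromoheptyl)benzene | BrCCCCCCCc1ccccc1 | starting material
10 | (7-phenylheptyl)magnesium bromide | Br[Mg]CCCCCCCc1ccccc1 | intermediate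
11 | (2S,6R)-2,6-dimethyl-4-methylidene-14-phenyltetradecan-1-ol | c1ccccc1CCCCCCCC[C@@H](C)CC(=C)C[C@H](C)CO | intermediate
12 | (2S,6R)-2,6-dimethyl-4-methylidene-14-phenyltetradecanal | c1ccccc1CCCCCCCC[C@@H](C)CC(=C)C[C@H](C)C=O | intermediate
13 | (2S,6R)-1,1-dimethoxy-2,6-dimethyl-4-methylidene-14-phenyltetradecane | c1ccccc1CCCCCCCC[C@@H](C)CC(=C)C[C@H](C)C(OC)OC | intermediate
14 | carbonyl oxide (Criegee zwitterion at C4) of (2S,6R)-1,1-dimethoxy-2,6-dimethyl-14-phenyltetradecan-4-one | c1ccccc1CCCCCCCC[C@@H](C)CC(=[O+][O-])C[C@H](C)C(OC)OC | intermediate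
15 | (2S,6R)-4-hydroperoxy-1,1,4-trimethoxy-2,6-dimethyl-14-phenyltetradecane, C4 epimers | c1ccccc1CCCCCCCC[C@@H](C)CC(OC)(OO)C[C@H](C)C(OC)OC | intermediate
16 | (4S)-3,6-dimethoxy-4-methyl-6-[(2R)-2-methyl-10-phenyldecyl]-1,2-dioxane, epimers at C3 and C6 | c1ccccc1CCCCCCCC[C@@H](C)CC1(OC)C[C@H](C)C(OC)OO1 | intermediate
17 | trimethylaluminium | C[Al](C)C | starting material
18 | C6 peroxycarbenium ion of 16 (C6=O1+; C3 methoxy, 4S methyl, (2R)-2-methyl-10-phenyldecyl on C6), drawn as ion pair with methoxytrimethylaluminate | c1ccccc1CCCCCCCC[C@@H](C)CC1=[O+]OC(OC)[C@@H](C)C1.CO[Al-](C)(C)C | intermediate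
19 | (4S,6R)-3-methoxy-4,6-dimethyl-6-[(2R)-2-methyl-10-phenyldecyl]-1,2-dioxane, epimers at C3 | c1ccccc1CCCCCCCC[C@@H](C)C[C@]1(C)C[C@H](C)C(OC)OO1 | intermediate
20 | tert-butyl[(1-methoxyethenyl)oxy]dimethylsilane | C=C(OC)O[Si](C)(C)C(C)(C)C | starting material
21 | C3 peroxycarbenium ion of 19 (C3=O2+; 4S methyl, 6R methyl and side chain), drawn as triflate ion pair | c1ccccc1CCCCCCCC[C@@H](C)C[C@]1(C)C[C@H](C)C=[O+]O1.[O-]S(=O)(=O)C(F)(F)F | intermediate
22 | methyl 2-[(3S,4S,6R)-4,6-dimethyl-6-[(2R)-2-methyl-10-phenyldecyl]-1,2-dioxan-3-yl]acetate | c1ccccc1CCCCCCCC[C@@H](C)C[C@]1(C)C[C@H](C)[C@H](CC(=O)OC)OO1 | intermediate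
23 | 2-[(3S,4S,6R)-4,6-dimethyl-6-[(2R)-2-methyl-10-phenyldecyl]-1,2-dioxan-3-yl]acetic acid | C[C@H](CCCCCCCCc1ccccc1)C[C@]1(C)C[C@H](C)[C@H](CC(=O)O)OO1 | target

**Count**

Total step count: 11. Longest linear sequence: 11 steps (1 to 23); compounds 3, 9, 17 and 20 enter as purchased reagents.

**Steps most likely to fail**

Step 9. The peroxyketal may ionise sluggishly or at both acetal carbons, the aluminium alkyl may reduce the O–O bond, ionisation at C6 may open the ring by loss of the peroxide oxygen, or methyl may be delivered with poor face selectivity. The fallback uses known chemistry, sets out from aldehyde 12 and comes back at ester 22.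
- Wittig olefination of 12 with methyl (triphenylphosphoranylidene)acetate (CH2Cl2, rt) should give methyl (2E,4S,8R)-4,8-dimethyl-6-methylidene-16-phenylhexadec-2-enoate F1.
- Mukaiyama–Isayama peroxidation of the electron-rich 1,1-disubstituted alkene of F1 should leave the enoate alone. With Co(thd)2 (thd = 2,2,6,6-tetramethylheptane-3,5-dionate, a diketonate of divalent cobalt; catalytic), O2 and Et3SiH in 1,2-dichloroethane it should give the tertiary silyl peroxide methyl (2E,4S,8R)-4,6,8-trimethyl-16-phenyl-6-[(triethylsilyl)peroxy]hexadec-2-enoate F2, with the C6 methyl arising from the former =CH2.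
- Desilylation (catalytic HCl in MeOH) should free methyl (2E,4S,8R)-6-hydroperoxy-4,6,8-trimethyl-16-phenylhexadec-2-enoate F3.
- Base-mediated intramolecular oxa-Michael addition (Et2NH, CF3CH2OH) should close the O2–C3 bond to the 1,2-dioxane-3-acetate.
- This route gives C6 as both epimers and C3 with substrate bias only, so 22 would have to be separated from its diastereomers.

Step 10. The secondary peroxycarbenium ion may lose the C4 proton (scrambling C4 through an enol peroxide), and the very reactive ketene acetal may add with eroded axial selectivity. The fallback sets out from 19 and comes back at 23, bypassing 22.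
- Hosomi–Sakurai allylation with the weaker and more selective nucleophile allyltrimethylsilane (SnCl4, CH2Cl2, −78 °C) should give (3S,4S,6R)-4,6-dimethyl-6-[(2R)-2-methyl-10-phenyldecyl]-3-(prop-2-en-1-yl)-1,2-dioxane F4.
- Ozonolysis of the terminal alkene (CH2Cl2/MeOH, −78 °C, then Me2S, which spares dialkyl peroxides) should give 2-[(3S,4S,6R)-4,6-dimethyl-6-[(2R)-2-methyl-10-phenyldecyl]-1,2-dioxan-3-yl]acetaldehyde F5.
- Pinnick oxidation (NaClO2, NaH2PO4, 2-methylbut-2-ene, t-BuOH/H2O) should give the acid 23 directly, so the carboxyl group arises by oxidative shortening of an allyl group and not from an enolate equivalent.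

Step 8. The primary ozonide may fragment in the unwanted sense (ketone plus formaldehyde oxide), or the methoxy hydroperoxide may lose hydrogen peroxide under acid faster than it cyclises. The fallback sets out from 13 and comes back at 16.
- Ozonolysis of 13 with reductive work-up (Me2S) should give the γ-keto acetal (2S,6R)-1,1-dimethoxy-2,6-dimethyl-14-phenyltetradecan-4-one F6.
- Acid-catalysed condensation of F6 with hydrogen peroxide (urea–H2O2, catalytic camphorsulfonic acid, MeOH, 0 °C to rt) is the known route from 1,4-dicarbonyl compounds to 3,6-dialkoxy-1,2-dioxanes and should give 16, now with both peroxide oxygens from H2O2.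

**Further compounds**

F1 | step 9 | methyl (2E,4S,8R)-4,8-dimethyl-6-methylidene-16-phenylhexadec-2-enoate | COC(=O)/C=C/[C@@H](C)CC(=C)C[C@H](C)CCCCCCCCc1ccccc1
F2 | step 9 | methyl (2E,4S,8R)-4,6,8-trimethyl-16-phenyl-6-[(triethylsilyl)peroxy]hexadec-2-enoate, C6 epimers | COC(=O)/C=C/[C@@H](C)CC(C)(OO[Si](CC)(CC)CC)C[C@H](C)CCCCCCCCc1ccccc1
F3 | step 9 | methyl (2E,4S,8R)-6-hydroperoxy-4,6,8-trimethyl-16-phenylhexadec-2-enoate, C6 epimers | COC(=O)/C=C/[C@@H](C)CC(C)(OO)C[C@H](C)CCCCCCCCc1ccccc1
F4 | step 10 | (3S,4S,6R)-4,6-dimethyl-6-[(2R)-2-methyl-10-phenyldecyl]-3-(prop-2-en-1-yl)-1,2-dioxane | C[C@H](CCCCCCCCc1ccccc1)C[C@]1(C)C[C@H](C)[C@H](CC=C)OO1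
F5 | step 10 | 2-[(3S,4S,6R)-4,6-dimethyl-6-[(2R)-2-methyl-10-phenyldecyl]-1,2-dioxan-3-yl]acetaldehyde | C[C@H](CCCCCCCCc1ccccc1)C[C@]1(C)C[C@H](C)[C@H](CC=O)OO1
F6 | step 8 | (2S,6R)-1,1-dimethoxy-2,6-dimethyl-14-phenyltetradecan-4-one | c1ccccc1CCCCCCCC[C@@H](C)CC(=O)C[C@H](C)C(OC)OC
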